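## Retrosynthetic overview

1. Target 33 ⇐ removal of the dioxolane and silyl ether from 32 ⇐ E-enol ester by Wittig union of C12 aldehyde 26 with the acyloxymethylene ylide 31, a fragment made separately from 3-methylbut-2-enoic acid.
2. 26 ⇐ ozonolysis of the C12 vinyl group; C3–OH from conjugate reduction/enolate hydroxylation of the vinylogous ester 22; C12 and C1 set by vinyl conjugate addition/kinetic protonation on dienone 20.
3. 20 ⇐ allylic oxidation of tricyclic enol ether 19 ⇐ intramolecular hetero-Diels–Alder reaction of cycloheptadienal 18, which closes the cyclohexane and dihydropyran rings together and sets C6 and C11.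
4. 18 ⇐ ester 16 ⇐ rhodium-catalysed [4+3] union of triene 10 (carries the masked acetonyl chain) with vinyldiazoacetate 14; this forms the seven-membered ring first and sets quaternary C9.
5. 10 ⇐ carboalumination of enyne 8 and Negishi coupling with bromoallyl ketal 5; ring order: seven-membered ring, then cyclohexane and pyran simultaneously.

The enantiomer of Rh2(PTAD)4 that gives the (1R,2S)-cyclopropane 15 and hence (4S)-16 is used in step 9.

Locants used for the tricyclic core from 19 on (not IUPAC): seven-membered ring C1–C2–C3–C11–C10–C9–C12; pyran C3–C4–O–C5–C6–C11 (C5 gem-dimethyl); cyclohexane C6–C7–C8–C9–C10–C11 (C9 methyl). In the target C1 bears CH2COCH3, C2 is the ring ketone, C3 bears OH and C12 bears the enol ester.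

## Route

Step 1
Reactants: 1 ethyl vinyl ether; 2 2,3-dibromoprop-1-ene
Product: 4 2-bromo-4-ethoxypenta-1,4-diene, via 1-ethoxyvinyllithium 3 (not isolated)
Conditions: t-BuLi, THF, −78 → 0 °C; then 2, −78 → 23 °C
Reagents that add atoms: none
Why: α-Lithiation of the enol ether gives an acyl-anion equivalent that displaces the allylic bromide (SN2 alkylation; the vinylic bromide is inert).

Step 2
Reactants: 4 2-bromo-4-ethoxypenta-1,4-diene
Product: 5 2-(2-bromoprop-2-en-1-yl)-2-methyl-1,3-dioxolane
Conditions: HOCH2CH2OH, PPTS (cat.), 4 Å MS, CH2Cl2, 0 → 23 °C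
Reagents that add atoms: ethane-1,2-diol, OCCO
Why: Acid-catalysed transketalisation: the diol adds to the protonated enol ether and expels ethanol, so the isomerisation-prone β,γ-unsaturated ketone is never set free.

Step 3
Reactants: 6 2-cyclopropylpropan-2-ol
Product: 7 5-bromo-2-methylpent-2-ene
Conditions: 48% aq. HBr, 0 °C
Reagents that add atoms: hydrogen bromide, Br
Why: Julia cyclopropylcarbinyl-to-homoallyl rearrangement: ionisation of the tertiary alcohol and ring opening by bromide give the trisubstituted homoallylic bromide.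

Step 4
Reactants: 7 5-bromo-2-methylpent-2-ene
Product: 8 6-methylhept-5-en-1-yne
Conditions: LiC≡CH·H2NCH2CH2NH2, DMSO, 10 → 23 °C
Reagents that add atoms: lithium acetylide (ethylenediamine complex), [Li]C#C
Why: SN2 alkylation of acetylide by the primary bromide in a dipolar aprotic solvent.

Step 5
Reactants: 8 6-methylhept-5-en-1-yne; 5 2-(2-bromoprop-2-en-1-yl)-2-methyl-1,3-dioxolane
Product: 10 2-[(3E)-4,8-dimethyl-2-methylidenenona-3,7-dien-1-yl]-2-methyl-1,3-dioxolane, via (E)-alkenyldimethylalane 9 (not isolated)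
Conditions: Me3Al (2 equiv), Cp2ZrCl2 (0.2 equiv), ClCH2CH2Cl, 23 °C; then 5, Pd(PPh3)4 (5 mol %), ZnCl2 (1 equiv), THF, 23 °C
Reagents that add atoms: trimethylaluminium, C[Al](C)C
Why: Negishi zirconium-catalysed carboalumination adds Me–Al syn across the alkyne, fixing the E trisubstituted alkene, and the alkenylalane is cross-coupled (Negishi coupling) with the 2-bromoalkene with retention.

Step 6
Reactants: 11 methyl 3-oxobutanoate
Product: 12 methyl 2-diazo-3-oxobutanoate
Conditions: 4-acetamidobenzenesulfonyl azide, Et3N, MeCN, 0 → 23 °C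
Reagents that add atoms: 4-acetamidobenzenesulfonyl azide, CC(=O)Nc1ccc(cc1)S(=O)(=O)N=[N+]=[N-]
Why: Regitz diazo transfer to the activated methylene.

Step 7
Reactants: 12 methyl 2-diazo-3-oxobutanoate
Product: 13 methyl 2-diazo-3-hydroxybutanoate (racemic)
Conditions: NaBH4, MeOH, 0 °C
Reagents that add atoms: none
Why: Chemoselective borohydride reduction of the ketone leaves the diazo ester intact; the racemic carbinol centre is destroyed in step 8.

Step 8
Reactants: 13 methyl 2-diazo-3-hydroxybutanoate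
Product: 14 methyl 2-diazobut-3-enoate
Conditions: POCl3, Et3N, CH2Cl2, 0 °C; used at once as a cold hexane solution
Reagents that add atoms: none
Why: Dehydration (O-phosphorylation then E2 elimination) gives the vinyldiazoacetate.

Step 9
Reactants: 10 2-[(3E)-4,8-dimethyl-2-methylidenenona-3,7-dien-1-yl]-2-methyl-1,3-dioxolane; 14 methyl 2-diazobut-3-enoate
Product: 16 methyl (4S)-4-methyl-6-[(2-methyl-1,3-dioxolan-2-yl)methyl]-4-(4-methylpent-3-en-1-yl)cyclohepta-1,5-diene-1-carboxylate, via cis-divinylcyclopropane 15 (not isolated)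
Conditions: Rh2(PTAD)4 (dirhodium tetrakis[(1-adamantyl)(phthalimido)acetate], 1 mol %, the antipode that furnishes 15), hexanes, −26 → 23 °C, 14 added over 2 h; then 60 °C, 1 h
Reagents that add atoms: none
Why: Formal [4+3] cycloaddition by tandem cyclopropanation/Cope rearrangement: the chiral rhodium vinylcarbenoid cyclopropanates only the terminal 1,1-disubstituted alkene, and the boat-type Cope rearrangement of the cis-divinylcyclopropane transfers that chirality and the E geometry to the quaternary centre (C9 of the core).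

Step 10
Reactants: 16 cycloheptadiene ester
Product: 17 [(4S)-4-methyl-6-[(2-methyl-1,3-dioxolan-2-yl)methyl]-4-(4-methylpent-3-en-1-yl)cyclohepta-1,5-dien-1-yl]methanol
Conditions: i-Bu2AlH (2.5 equiv), CH2Cl2, −78 °C; Rochelle salt work-up
Reagents that add atoms: none
Why: Hydride reduction of the conjugated ester to the allylic alcohol; the dioxolane and the alkenes are inert.

Step 11
Reactants: 17 allylic alcohol
Product: 18 (4S)-4-methyl-6-[(2-methyl-1,3-dioxolan-2-yl)methyl]-4-(4-methylpent-3-en-1-yl)cyclohepta-1,5-diene-1-carbaldehyde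
Conditions: MnO2, CH2Cl2, 23 °C
Reagents that add atoms: none
Why: Selective allylic oxidation of the primary allylic alcohol to the enal.

Step 12
Reactants: 18 cycloheptadienal
Product: 19 (6R,9S,11S)-tricyclic dienyl ether (C1=C12 and C3=C4 double bonds; C2 is CH2; C1 carries the (2-methyl-1,3-dioxolan-2-yl)methyl group)
Conditions: BF3·OEt2 (0.3 equiv), CH2Cl2, −78 °C; Et3N quench
Reagents that add atoms: none
Why: Lewis-acid-promoted intramolecular inverse-electron-demand hetero-Diels–Alder reaction: the chain on C9 can reach only one face of the enal, with its tether endo, which sets C11 and C6 (ring-fusion hydrogens cis) relative to C9 and closes the cyclohexane and dihydropyran rings in one step.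

Step 13
Reactants: 19 tricyclic dienyl ether
Product: 20 (6R,9S,11S)-tricyclic dienone (as 19 but C2 is C=O)
Conditions: CrO3, 3,5-dimethylpyrazole, CH2Cl2, −20 °C
Reagents that add atoms: chromium trioxide, O=[Cr](=O)=O
Why: Allylic oxidation of the only doubly allylic CH2 (C2, flanked by the enol ether and the ring alkene) gives the cross-conjugated dienone.

Step 14
Reactants: 20 tricyclic dienone
Product: 22 (1S,6R,9S,11S,12S)-12-vinyl ketone (C2 ketone; C3=C4 enol ether; C1 side chain trans to the vinyl group), via trimethylsilyl enol ether 21 (not isolated)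
Conditions: CH2=CHMgBr (2 equiv), CuBr·SMe2 (20 mol %), Me3SiCl, HMPA, THF, −78 → −40 °C; then n-Bu4NF, AcOH, THF, −78 °C
Reagents that add atoms: vinylmagnesium bromide, C=C[Mg]Br
Why: Copper-catalysed conjugate addition to the enone (the vinylogous ester is less electrophilic) brings the vinyl group to C12 on the convex face, syn to the C9 methyl and anti to the C6–C8 bridge, and fluoride-triggered kinetic protonation of the silyl enol ether delivers H to C1 from the same open face, leaving the side chain trans to the vinyl group.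

Step 15
Reactants: 22 12-vinyl ketone
Product: 25 (1S,3R,6R,9S,11S,12S)-3-(trimethylsilyloxy) ketone (C3 O-silylated carbinol; C4 is CH2), via potassium enolate 23 (not isolated), via potassium alkoxide 24 (not isolated)
Conditions: K[(s-Bu)3BH] (1.1 equiv), THF, −78 °C; 2-(benzenesulfonyl)-3-phenyloxaziridine (1.5 equiv), −78 °C; then Me3SiCl, −78 → 0 °C
Reagents that add atoms: 2-(benzenesulfonyl)-3-phenyloxaziridine, O=S(=O)(c1ccccc1)N1OC1c1ccccc1; chlorotrimethylsilane, C[Si](C)(C)Cl
Why: Conjugate hydride reduction of the β-alkoxy enone gives the tetrasubstituted enolate regiospecifically, and Davis-type electrophilic hydroxylation on the convex face (anti to C10 and the gem-dimethyl pyran) sets C3 with oxygen cis to H-11; silylation masks the tertiary alcohol.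

Step 16
Reactants: 25 3-(trimethylsilyloxy) ketone
Product: 26 (1S,3R,6R,9S,11S,12S)-12-carbaldehyde
Conditions: O3, CH2Cl2, −78 °C; then Me2S, −78 → 23 °C
Reagents that add atoms: ozone, [O-][O+]=O
Why: Ozonolysis with reductive work-up cleaves the only remaining C=C to the C12 aldehyde without touching the silyl ether or the dioxolane.

Step 17
Reactants: 27 3-methylbut-2-enoic acid; 28 chloromethyl chlorosulfate
Product: 29 chloromethyl 3-methylbut-2-enoate
Conditions: NaHCO3, n-Bu4N·HSO4 (10 mol %), CH2Cl2/H2O, 23 °C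
Reagents that add atoms: none
Why: Phase-transfer O-alkylation of the carboxylate; chlorosulfate is the better leaving group, so the chloromethyl ester results.

Step 18
Reactants: 29 chloromethyl 3-methylbut-2-enoate
Product: 30 {[(3-methylbut-2-enoyl)oxy]methyl}triphenylphosphonium chloride
Conditions: PPh3, toluene, 110 °C
Reagents that add atoms: triphenylphosphine, c1ccc(cc1)P(c1ccccc1)c1ccccc1
Why: SN2 quaternisation of the phosphine by the activated chloromethyl ester.

Step 19
Reactants: 26 12-carbaldehyde; 30 phosphonium chloride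
Product: 32 silyl- and dioxolane-protected target with the (E)-enol ester, via acyloxymethylene ylide 31 (not isolated)
Conditions: 30 (2.5 equiv), NaN(SiMe3)2 (2.4 equiv), THF, −78 °C; then 26, −78 → 0 °C
Reagents that add atoms: none
Why: Wittig olefination with the Anders–Gaßner acyloxymethylene ylide reacts at the aldehyde in preference to the hindered ketone and installs the enol ester directly; the E isomer is separated from the Z isomer by chromatography.

Step 20
Reactants: 32 protected target
Product: 33 target (1S,3R,6R,9S,11S,12S)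
Conditions: PPTS (0.3 equiv), acetone/H2O (9:1), 45 °C
Reagents that add atoms: water, O
Why: Mild acid hydrolysis removes the dioxolane and the trimethylsilyl ether while the enol ester and the α-ketol survive.

## Compound list

1 | ethyl vinyl ether | C=COCC | starting material
2 | 2,3-dibromoprop-1-ene | C=C(Br)CBr | starting material
3 | 1-ethoxyvinyllithium | [Li]C(=C)OCC | intermediate
4 | 2-bromo-4-ethoxypenta-1,4-diene | C=C(Br)CC(=C)OCC | intermediate
5 | 2-(2-bromoprop-2-en-1-yl)-2-methyl-1,3-dioxolane | CC1(CC(Br)=C)OCCO1 | intermediate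
6 | 2-cyclopropylpropan-2-ol | CC(C)(O)C1CC1 | starting material
7 | 5-bromo-2-methylpent-2-ene | CC(C)=CCCBr | intermediate
8 | 6-methylhept-5-en-1-yne | C#CCCC=C(C)C | intermediate
9 | [(1E)-2,6-dimethylhepta-1,5-dien-1-yl]dimethylalane | C[Al](C)/C=C(\C)CCC=C(C)C | intermediate
10 | 2-[(3E)-4,8-dimethyl-2-methylidenenona-3,7-dien-1-yl]-2-methyl-1,3-dioxolane | C=C(CC1(C)OCCO1)/C=C(\C)CCC=C(C)C | intermediate
11 | methyl 3-oxobutanoate | COC(=O)CC(C)=O | starting material
12 | methyl 2-diazo-3-oxobutanoate | COC(=O)C(=[N+]=[N-])C(C)=O | intermediate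
13 | methyl 2-diazo-3-hydroxybutanoate (racemic) | COC(=O)C(=[N+]=[N-])C(C)O | intermediate
14 | methyl 2-diazobut-3-enoate | COC(=O)C(=[N+]=[N-])C=C | intermediate
15 | methyl (1R,2S)-2-[(1E)-2,6-dimethylhepta-1,5-dien-1-yl]-1-ethenyl-2-[(2-methyl-1,3-dioxolan-2-yl)methyl]cyclopropane-1-carboxylate | COC(=O)[C@@]1(C=C)C[C@]1(CC2(C)OCCO2)/C=C(\C)CCC=C(C)C | intermediate
16 | methyl (4S)-4-methyl-6-[(2-methyl-1,3-dioxolan-2-yl)methyl]-4-(4-methylpent-3-en-1-yl)cyclohepta-1,5-diene-1-carboxylate | COC(=O)C1=CC[C@](C)(CCC=C(C)C)C=C(CC2(C)OCCO2)C1 | intermediate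
17 | [(4S)-4-methyl-6-[(2-methyl-1,3-dioxolan-2-yl)methyl]-4-(4-methylpent-3-en-1-yl)cyclohepta-1,5-dien-1-yl]methanol | OCC1=CC[C@](C)(CCC=C(C)C)C=C(CC2(C)OCCO2)C1 | intermediate
18 | (4S)-4-methyl-6-[(2-methyl-1,3-dioxolan-2-yl)methyl]-4-(4-methylpent-3-en-1-yl)cyclohepta-1,5-diene-1-carbaldehyde | O=CC1=CC[C@](C)(CCC=C(C)C)C=C(CC2(C)OCCO2)C1 | intermediate
19 | (6R,9S,11S)-tricyclic dienyl ether: C1=C12 and C3=C4, C2 CH2, C1 bearing CH2-(2-methyl-1,3-dioxolan-2-yl), H-6 and H-11 cis | C1C(CC4(C)OCCO4)=C[C@@]2(C)CC[C@@H]3[C@H](C2)C1=COC3(C)C | intermediate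
20 | (6R,9S,11S)-tricyclic dienone: as 19 with C2 as C=O | O=C1C(CC4(C)OCCO4)=C[C@@]2(C)CC[C@@H]3[C@H](C2)C1=COC3(C)C | intermediate
21 | trimethylsilyl enol ether of 22 (C1=C2–OSiMe3, C12 vinyl as in 22) | CC4(OCCO4)CC1=C(O[Si](C)(C)C)C2=COC(C)(C)[C@@H]3CC[C@@](C)(C[C@@H]32)[C@H]1C=C | intermediate
22 | (1S,6R,9S,11S,12S)-12-vinyl ketone: C2 ketone, C3=C4 enol ether, C1 CH2-dioxolane chain trans to vinyl | CC4(OCCO4)C[C@@H]1C(=O)C2=COC(C)(C)[C@@H]3CC[C@@](C)(C[C@@H]32)[C@H]1C=C | intermediate
23 | potassium enolate of 4-hydro-22 (C2(OK)=C3, C4 CH2) | CC4(OCCO4)C[C@@H]1C(O[K])=C2COC(C)(C)[C@@H]3CC[C@@](C)(C[C@@H]32)[C@H]1C=C | intermediate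
24 | potassium alkoxide of the C3 ketol (C3–OK, 3R) | CC4(OCCO4)C[C@@H]1C(=O)[C@]2(O[K])COC(C)(C)[C@@H]3CC[C@@](C)(C[C@@H]32)[C@H]1C=C | intermediate
25 | (1S,3R,6R,9S,11S,12S)-3-(trimethylsilyloxy) ketone: C2 ketone, C3–OSiMe3, C12 vinyl, C1 CH2-dioxolane chain | CC4(OCCO4)C[C@@H]1C(=O)[C@]2(O[Si](C)(C)C)COC(C)(C)[C@@H]3CC[C@@](C)(C[C@@H]32)[C@H]1C=C | intermediate
26 | (1S,3R,6R,9S,11S,12S)-12-carbaldehyde: as 25 with CHO in place of vinyl | CC4(OCCO4)C[C@@H]1C(=O)[C@]2(O[Si](C)(C)C)COC(C)(C)[C@@H]3CC[C@@](C)(C[C@@H]32)[C@H]1C=O | intermediate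
27 | 3-methylbut-2-enoic acid | CC(C)=CC(=O)O | starting material
28 | chloromethyl chlorosulfate | ClCOS(=O)(=O)Cl | starting material
29 | chloromethyl 3-methylbut-2-enoate | CC(C)=CC(=O)OCCl | intermediate
30 | {[(3-methylbut-2-enoyl)oxy]methyl}triphenylphosphonium chloride | CC(C)=CC(=O)OC[P+](c1ccccc1)(c1ccccc1)c1ccccc1.[Cl-] | intermediate
31 | (triphenyl-λ5-phosphanylidene)methyl 3-methylbut-2-enoate (ylide) | CC(C)=CC(=O)OC=P(c1ccccc1)(c1ccccc1)c1ccccc1 | intermediate
32 | protected target: C12 (E)-CH=CH–O–CO–CH=CMe2, C3–OSiMe3, C1 CH2-dioxolane chain (1S,3R,6R,9S,11S,12S) | CC4(OCCO4)C[C@@H]1C(=O)[C@]2(O[Si](C)(C)C)COC(C)(C)[C@@H]3CC[C@@](C)(C[C@@H]32)[C@H]1/C=C/OC(=O)C=C(C)C | intermediate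
33 | target CNP0237201.2 (1S,3R,6R,9S,11S,12S): C1 CH2COCH3, C2 ketone, C3 OH, C12 (E)-enol 3-methylbut-2-enoate | CC(=O)C[C@@H]1C(=O)[C@]2(O)COC(C)(C)[C@@H]3CC[C@@](C)(C[C@@H]32)[C@H]1/C=C/OC(=O)C=C(C)C | target

## Step count and risks

Total step count: 20.
Longest linear sequence: 13 steps (1, 2, 5, 9, 10, 11, 12, 13, 14, 15, 16, 19, 20; the branches through steps 3–4 and through steps 6–8 are equally long).

Steps most likely to fail:

Step 9. The cycloaddition is established for the parent triene but not for a diene with a substituent on the terminal alkene. The cyclopropanation could give the trans-divinylcyclopropane, attack the dioxolane oxygens, or proceed with lower enantioselectivity. The fallback sets out from 8 (with 14) and comes back at 20. Alkenylalane 9 from 8 is coupled with vinyl bromide (Pd(PPh3)4, ZnCl2) to give (3E)-4,8-dimethylnona-1,3,7-triene F1. The [4+3] reaction of F1 with 14 (Rh2(PTAD)4 of the required handedness) gives methyl (4S)-4-methyl-4-(4-methylpent-3-en-1-yl)cyclohepta-1,5-diene-1-carboxylate F2. Reduction with i-Bu2AlH gives the allylic alcohol F3, MnO2 gives the enal F4, BF3·OEt2 gives the side-chain-free tricyclic dienyl ether F5, and CrO3/3,5-dimethylpyrazole gives the side-chain-free dienone F6. Iodine and pyridine then give the 1-iodo dienone F7. Negishi coupling of F7 with [(2-methyl-1,3-dioxolan-2-yl)methyl]zinc bromide F8 (from 2-(bromomethyl)-2-methyl-1,3-dioxolane, zinc dust and LiCl in THF; PdCl2(dppf) catalyst) installs the side chain and gives 20.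

Step 14. The enone is α-substituted and its β-carbon is neopentyl, and the configuration at C1 depends on the face of a kinetic protonation. The fallback sets out from 20 and comes back at 22. The conjugate addition is run as before but the silyl enol ether 21 is isolated. PhSeCl (CH2Cl2, −78 °C) converts it into the 1-(phenylselanyl) ketone F9. Bu3SnH/AIBN (benzene, 80 °C) then generates the planar C1 radical, which takes a hydrogen atom from the bulky stannane on the open face. C1 is thus set by radical hydrogen-atom transfer instead of enolate protonation, giving 22.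

Step 19. The acyloxymethylene ylide typically gives E/Z mixtures, and the aldehyde is epimerisable at C12 under basic conditions. The fallback sets out from 26 (with acid 27) and comes back at 33. Takai–Utimoto olefination of 26 with 2-(dichloromethyl)-4,4,5,5-tetramethyl-1,3,2-dioxaborolane (CrCl2, lithium iodide, THF) gives the (E)-alkenyl pinacol boronate F10. KHF2 in aqueous methanol gives the potassium (E)-alkenyltrifluoroborate F11, with loss of the silyl ether. Copper-mediated oxidative coupling with 27 (Cu(OAc)2, DMAP, 4 Å MS, O2, CH2Cl2) gives the (E)-enol ester F12 with retention of alkene geometry. The hydrolysis conditions of step 20 then give 33.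

## Further compounds

F1 | step 9 | (3E)-4,8-dimethylnona-1,3,7-triene | C=C/C=C(\C)CCC=C(C)C
F2 | step 9 | methyl (4S)-4-methyl-4-(4-methylpent-3-en-1-yl)cyclohepta-1,5-diene-1-carboxylate | COC(=O)C1=CC[C@](C)(CCC=C(C)C)C=CC1
F3 | step 9 | [(4S)-4-methyl-4-(4-methylpent-3-en-1-yl)cyclohepta-1,5-dien-1-yl]methanol | OCC1=CC[C@](C)(CCC=C(C)C)C=CC1
F4 | step 9 | (4S)-4-methyl-4-(4-methylpent-3-en-1-yl)cyclohepta-1,5-diene-1-carbaldehyde | O=CC1=CC[C@](C)(CCC=C(C)C)C=CC1
F5 | step 9 | (6R,9S,11S)-tricyclic dienyl ether without C1 side chain | C1C=C[C@@]2(C)CC[C@@H]3[C@H](C2)C1=COC3(C)C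
F6 | step 9 | (6R,9S,11S)-tricyclic dienone without C1 side chain | O=C1C=C[C@@]2(C)CC[C@@H]3[C@H](C2)C1=COC3(C)C
F7 | step 9 | (6R,9S,11S)-1-iodo tricyclic dienone | O=C1C(I)=C[C@@]2(C)CC[C@@H]3[C@H](C2)C1=COC3(C)C
F8 | step 9 | [(2-methyl-1,3-dioxolan-2-yl)methyl]zinc bromide | CC1(C[Zn]Br)OCCO1
F9 | step 14 | 1-(phenylselanyl) derivative of 22 (selenium on the convex face) | CC4(OCCO4)C[C@]1([Se]c5ccccc5)C(=O)C2=COC(C)(C)[C@@H]3CC[C@@](C)(C[C@@H]32)[C@H]1C=C
F10 | step 19 | (E)-alkenyl pinacol boronate from 26 | CC4(OCCO4)C[C@@H]1C(=O)[C@]2(O[Si](C)(C)C)COC(C)(C)[C@@H]3CC[C@@](C)(C[C@@H]32)[C@H]1/C=C/B5OC(C)(C)C(C)(C)O5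
F11 | step 19 | potassium (E)-alkenyltrifluoroborate with free C3 hydroxyl | CC4(OCCO4)C[C@@H]1C(=O)[C@]2(O)COC(C)(C)[C@@H]3CC[C@@](C)(C[C@@H]32)[C@H]1/C=C/[B-](F)(F)F.[K+]
F12 | step 19 | dioxolane-protected target with free C3 hydroxyl | CC4(OCCO4)C[C@@H]1C(=O)[C@]2(O)COC(C)(C)[C@@H]3CC[C@@](C)(C[C@@H]32)[C@H]1/C=C/OC(=O)C=C(C)C
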